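**Plan**
- Retrosynthesis: after two silyl ethers are unmasked, ring D is cut across its O–CMe2 bond and its CH2–CH2 bond into isobutene and a ring B o-quinone methide, which is traced to a 3'-hydroxymethyl-4'-phenol; the benzylic carbon is then cut from C3'.
- Ring C is cut at O1–C2, and the C3–C1' bond is traced through a 1,2-aryl shift to a chalcone, which is cut at Cα=Cβ into a ring A methyl ketone and a ring B aldehyde.
- Forward: the ring B aldehyde and ring A ketone are condensed to the chalcone; aryl shift and acid close ring C; protecting groups are exchanged so that only 4'-OH is free and O6' carries a bulky silyl group; C3' is hydroxymethylated; ring D is closed last.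
- Enabling feature: ring D is a 2,2-dimethyl-3,4-dihydro-2H-pyran fused to ring B through C3' (carbon) and C4' (oxygen). Its non-aromatic atoms are O4' and the C3' methylene (the termini of a C3'-methylene/C4'-oxo quinone methide) plus the CH2 and CMe2 carbons of isobutene.
- Stereochemistry: the target has no stereocentre. The chalcone E-alkene is thermodynamic, and the one transient sp3 stereocentre (acetal 9, racemic) is erased when ring C aromatizes.

Key step: step 12

Remark: isoflavone numbering is used (ring A C5–C8, ring B primed, C1' bonded to C3). The regiochemistry of step 10 rests on steric shielding of C5' by the 6'-silyl ether, which is why the benzyl/silyl exchange of steps 8 and 9 is accepted.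

**Step 1**
Reactants: 1 5-methoxyresorcinol
Product: 3 2,4-dihydroxy-6-methoxybenzaldehyde, via aryl iminium chloride 2 (not isolated)
Conditions: POCl3, DMF, EtOAc, 0 °C to rt; then H2O, 60 °C
Reagents that add atoms: N,N-dimethylformamide CN(C)C=O; water O
Why: Vilsmeier–Haack formylation, in which the chloroiminium ion should attack the carbon para to a free hydroxyl (flanked by OH and OMe) in preference to the carbon between the two hydroxyls, and hydrolysis of 2 releases the aldehyde; the 2,6-dihydroxy-4-methoxy isomer should be removable by crystallization.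

**Step 2**
Reactants: 3 2,4-dihydroxy-6-methoxybenzaldehyde
Product: 4 4-(benzyloxy)-2-hydroxy-6-methoxybenzaldehyde
Conditions: BnBr (1.0 equiv), K2CO3, acetone, rt
Reagents that add atoms: benzyl bromide BrCc1ccccc1
Why: Williamson etherification under weak base should select the more acidic 4-hydroxyl para to the formyl group, because the 2-hydroxyl is held in a hydrogen bond to the carbonyl.

**Step 3**
Reactants: 4 4-(benzyloxy)-2-hydroxy-6-methoxybenzaldehyde
Product: 5 4-(benzyloxy)-2-methoxy-6-(methoxymethoxy)benzaldehyde
Conditions: MOMCl, i-Pr2NEt, CH2Cl2, 0 °C to 40 °C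
Reagents that add atoms: chloromethyl methyl ether COCCl
Why: amine-mediated O-alkylation (MOM acetal formation) masks the remaining hydrogen-bonded phenol with a group that is base-stable for the aldol step and acid-labile in the presence of the benzyl ether.

**Step 4**
Reactants: 6 2,4-dihydroxyacetophenone
Product: 7 2-hydroxy-4-(methoxymethoxy)acetophenone
Conditions: MOMCl (1.1 equiv), K2CO3, acetone, rt
Reagents that add atoms: chloromethyl methyl ether COCCl
Why: Williamson-type alkylation should occur only at the 4-hydroxyl, since the 2-hydroxyl is chelated to the ketone and must stay free for the later closure of ring C.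

**Step 5**
Reactants: 5 4-(benzyloxy)-2-methoxy-6-(methoxymethoxy)benzaldehyde; 7 2-hydroxy-4-(methoxymethoxy)acetophenone
Product: 8 (E)-3-[4-(benzyloxy)-2-methoxy-6-(methoxymethoxy)phenyl]-1-[2-hydroxy-4-(methoxymethoxy)phenyl]prop-2-en-1-one
Conditions: KOH, EtOH–H2O, rt
Reagents that add atoms: none
Why: Claisen–Schmidt condensation of the methyl ketone enolate with the non-enolizable aldehyde, with E1cB dehydration giving the conjugated E-enone as the thermodynamic geometry; MOM and benzyl ethers are stable to hydroxide.

**Step 6**
Reactants: 8 the (E)-chalcone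
Product: 9 2-[4-(benzyloxy)-2-methoxy-6-(methoxymethoxy)phenyl]-1-[2-hydroxy-4-(methoxymethoxy)phenyl]-3,3-dimethoxypropan-1-one (racemic)
Conditions: Tl(NO3)3·3H2O (1.1 equiv), MeOH–CH(OMe)3, rt
Reagents that add atoms: methanol CO
Why: oxidative 1,2-aryl migration of a chalcone by trivalent thallium, in which oxythallation of the enone is followed by shift of the electron-rich ring B from Cβ to Cα as monovalent thallium leaves and methanol traps the oxocarbenium ion as the dimethyl acetal; the new stereocentre is formed racemic and is erased in step 7.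

**Step 7**
Reactants: 9 the dimethyl acetal
Product: 11 4'-benzyloxy-7,6'-dihydroxy-2'-methoxyisoflavone, via bis-MOM isoflavone 10 (not isolated)
Conditions: 10% aq. HCl, MeOH, 60 °C
Reagents that add atoms: none
Why: acid-catalysed cyclization–elimination (isoflavone synthesis from a formyl-deoxybenzoin acetal), in which the free ketone ortho-hydroxyl attacks the ionized acetal and loss of methanol aromatizes ring C to 10 before the same acid removes both MOM acetals; the benzyl ether is stable to these conditions.

**Step 8**
Reactants: 11 4'-benzyloxy-7,6'-dihydroxy-2'-methoxyisoflavone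
Product: 12 4'-benzyloxy-2'-methoxy-7,6'-bis(triisopropylsilyloxy)isoflavone
Conditions: TIPSOTf (2.5 equiv), 2,6-lutidine, CH2Cl2, 0 °C to rt
Reagents that add atoms: triisopropylsilyl triflate CC(C)[Si](C(C)C)(C(C)C)OS(=O)(=O)C(F)(F)F
Why: O-silylation with a silyl triflate and a hindered pyridine base should cap both phenols, including the hindered 6'-hydroxyl next to the biaryl bond, and places the bulky group beside C5'.

**Step 9**
Reactants: 12 4'-benzyloxy-2'-methoxy-7,6'-bis(triisopropylsilyloxy)isoflavone
Product: 13 4'-hydroxy-2'-methoxy-7,6'-bis(triisopropylsilyloxy)isoflavone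
Conditions: H2 (1 atm), Pd/C, EtOAc, rt
Reagents that add atoms: none
Why: catalytic hydrogenolysis of the benzyl ether leaves silyl ethers untouched and, if stopped after uptake of one equivalent of hydrogen, should spare the more slowly reduced C2=C3 bond of the chromone.

**Step 10**
Reactants: 13 4'-hydroxy-2'-methoxy-7,6'-bis(triisopropylsilyloxy)isoflavone
Product: 14 3'-formyl-4'-hydroxy-2'-methoxy-7,6'-bis(triisopropylsilyloxy)isoflavone
Conditions: MgCl2, Et3N, (CH2O)n, MeCN, reflux; then dilute HCl
Reagents that add atoms: paraformaldehyde (as formaldehyde) C=O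
Why: magnesium phenoxide-directed ortho-formylation (Casnati–Skattebøl) delivers formaldehyde only ortho to the free 4'-hydroxyl, with a second formaldehyde as hydride acceptor; of the two ortho carbons, C5' is flanked by the triisopropylsilyloxy group and C3' only by methoxy, so attack should go to C3'.

**Step 11**
Reactants: 14 3'-formyl-4'-hydroxy-2'-methoxy-7,6'-bis(triisopropylsilyloxy)isoflavone
Product: 15 4'-hydroxy-3'-(hydroxymethyl)-2'-methoxy-7,6'-bis(triisopropylsilyloxy)isoflavone
Conditions: NaBH4, THF–EtOH, 0 °C
Reagents that add atoms: none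
Why: borohydride 1,2-reduction of the aromatic aldehyde should be much faster at 0 °C than attack on the chromone carbonyl, a vinylogous ester; the sensitive o-hydroxybenzyl alcohol is worked up under neutral conditions and used without storage.

**Step 12**
Reactants: 15 4'-hydroxy-3'-(hydroxymethyl)-2'-methoxy-7,6'-bis(triisopropylsilyloxy)isoflavone; 16 isobutene
Product: 18 7,6'-bis-O-triisopropylsilyl glycyrrhizaisoflavone C, via o-quinone methide 17 (not isolated)
Conditions: isobutene (large excess, condensed in), toluene, sealed tube, 140 °C
Reagents that add atoms: none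
Why: Heating 15 expels water between the benzylic hydroxyl and the ortho 4'-hydroxyl to give o-quinone methide 17 (C3'=CH2, C4'=O), an electron-poor 1-oxadiene that isobutene should trap in an inverse-electron-demand hetero-Diels–Alder reaction, the established thermal route from o-hydroxybenzyl alcohols and alkenes to chromans. Ring D closes in the [4+2] mode (four heterodiene atoms plus two alkene atoms) through an asynchronous transition state in which the C–C bond between the alkene CH2 and the exocyclic methylene runs ahead of the O4'–CMe2 bond. No stereocentre arises, because the new quaternary carbon carries two methyl groups and both new ring carbons next to it are CH2. The step needs regioselectivity (oxygen to the disubstituted carbon) and site selectivity (O4' only): the first follows from the polarization of isobutene, whose CH2 end is nucleophilic and whose disubstituted carbon bears the developing positive charge; the second is fixed by the substrate, where O2' is a methyl ether, O6' is para to the benzylic carbon and silylated, and O4' is the only ortho hydroxyl. Re-aromatization of ring B makes the addition irreversible, and the large excess of alkene should outrun self-condensation of 17.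

**Step 13**
Reactants: 18 7,6'-bis-O-triisopropylsilyl glycyrrhizaisoflavone C
Product: 19 glycyrrhizaisoflavone C
Conditions: Bu4NF, AcOH, THF, 0 °C
Reagents that add atoms: none
Why: fluoride-induced cleavage of both aryl silyl ethers (Si–F bond formation), buffered with acetic acid so that no free phenoxide attacks the chromone; the chroman ether and the methyl ether are inert.

**Compound list**
1 | 5-methoxyresorcinol (5-methoxybenzene-1,3-diol) | COc1cc(O)cc(O)c1 | starting material
2 | (2,4-dihydroxy-6-methoxybenzylidene)dimethyliminium chloride | COc1cc(O)cc(O)c1C=[N+](C)C.[Cl-] | intermediate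
3 | 2,4-dihydroxy-6-methoxybenzaldehyde | COc1cc(O)cc(O)c1C=O | intermediate
4 | 4-(benzyloxy)-2-hydroxy-6-methoxybenzaldehyde | COc1cc(OCc2ccccc2)cc(O)c1C=O | intermediate
5 | 4-(benzyloxy)-2-methoxy-6-(methoxymethoxy)benzaldehyde | COCOc1cc(OCc2ccccc2)cc(OC)c1C=O | intermediate
6 | 2,4-dihydroxyacetophenone | CC(=O)c1ccc(O)cc1O | starting material
7 | 2-hydroxy-4-(methoxymethoxy)acetophenone | CC(=O)c1ccc(OCOC)cc1O | intermediate
8 | (E)-3-[4-(benzyloxy)-2-methoxy-6-(methoxymethoxy)phenyl]-1-[2-hydroxy-4-(methoxymethoxy)phenyl]prop-2-en-1-one | COCOc1ccc(C(=O)/C=C/c2c(OC)cc(OCc3ccccc3)cc2OCOC)c(O)c1 | intermediate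
9 | 2-[4-(benzyloxy)-2-methoxy-6-(methoxymethoxy)phenyl]-1-[2-hydroxy-4-(methoxymethoxy)phenyl]-3,3-dimethoxypropan-1-one (racemic) | COCOc1ccc(C(=O)C(C(OC)OC)c2c(OC)cc(OCc3ccccc3)cc2OCOC)c(O)c1 | intermediate
10 | 4'-benzyloxy-2'-methoxy-7,6'-bis(methoxymethoxy)isoflavone | COCOc1ccc2c(c1)occ(-c1c(OC)cc(OCc3ccccc3)cc1OCOC)c2=O | intermediate
11 | 4'-benzyloxy-7,6'-dihydroxy-2'-methoxyisoflavone | COc1cc(OCc2ccccc2)cc(O)c1-c1coc2cc(O)ccc2c1=O | intermediate
12 | 4'-benzyloxy-2'-methoxy-7,6'-bis(triisopropylsilyloxy)isoflavone | COc1cc(OCc2ccccc2)cc(O[Si](C(C)C)(C(C)C)C(C)C)c1-c1coc2cc(O[Si](C(C)C)(C(C)C)C(C)C)ccc2c1=O | intermediate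
13 | 4'-hydroxy-2'-methoxy-7,6'-bis(triisopropylsilyloxy)isoflavone | COc1cc(O)cc(O[Si](C(C)C)(C(C)C)C(C)C)c1-c1coc2cc(O[Si](C(C)C)(C(C)C)C(C)C)ccc2c1=O | intermediate
14 | 3'-formyl-4'-hydroxy-2'-methoxy-7,6'-bis(triisopropylsilyloxy)isoflavone | COc1c(C=O)c(O)cc(O[Si](C(C)C)(C(C)C)C(C)C)c1-c1coc2cc(O[Si](C(C)C)(C(C)C)C(C)C)ccc2c1=O | intermediate
15 | 4'-hydroxy-3'-(hydroxymethyl)-2'-methoxy-7,6'-bis(triisopropylsilyloxy)isoflavone | COc1c(CO)c(O)cc(O[Si](C(C)C)(C(C)C)C(C)C)c1-c1coc2cc(O[Si](C(C)C)(C(C)C)C(C)C)ccc2c1=O | intermediate
16 | isobutene (2-methylpropene) | CC(C)=C | starting material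
17 | ring B o-quinone methide (C3' exocyclic methylene, C4' carbonyl; 2'-methoxy, 6'- and 7-triisopropylsilyloxy) | C=C1C(=O)C=C(O[Si](C(C)C)(C(C)C)C(C)C)C(c2coc3cc(O[Si](C(C)C)(C(C)C)C(C)C)ccc3c2=O)=C1OC | intermediate
18 | 7,6'-bis-O-triisopropylsilyl glycyrrhizaisoflavone C | COc1c2c(cc(O[Si](C(C)C)(C(C)C)C(C)C)c1-c1coc3cc(O[Si](C(C)C)(C(C)C)C(C)C)ccc3c1=O)OC(C)(C)CC2 | intermediate
19 | glycyrrhizaisoflavone C, 7-hydroxy-3-(7-hydroxy-5-methoxy-2,2-dimethylchroman-6-yl)chromen-4-one | COc1c2c(cc(O)c1-c1coc3cc(O)ccc3c1=O)OC(C)(C)CC2 | target

**Step count**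
Total: 13 steps. Longest linear sequence: 12 steps (steps 1–3 and 5–13, from 1).

**Steps most likely to fail**

1. Step 12. The quinone methide may form too slowly, or may be consumed by self-condensation (dimerization, or attack by unreacted 15) faster than an unactivated gaseous alkene can capture it. The fallback sets out from 15 and builds the same ring ionically in two stages. Ionization of the benzylic alcohol with BF3·OEt2 in CH2Cl2 at −78 °C in the presence of (2-methylallyl)trimethylsilane (Hosomi–Sakurai benzylation) should give 4'-hydroxy-2'-methoxy-3'-(3-methylbut-3-en-1-yl)-7,6'-bis(triisopropylsilyloxy)isoflavone F1. Catalytic p-TsOH in toluene at 60 °C should then protonate the 1,1-disubstituted alkene, and O4' should capture the tertiary cation (Markovnikov hydroalkoxylation). This returns to the route at 18.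

2. Step 10. Formylation may leak to C5', may stall at a carbon flanked on both sides, or hot amine and the methanol formed may erode the 7-silyl ether. The fallback sets out from 13 and uses a boron template instead of magnesium, arriving directly at the alcohol oxidation level. PhB(OH)2, paraformaldehyde and catalytic propionic acid in refluxing toluene with water removal should deliver formaldehyde through a cyclic phenoxyboronate, which is more sensitive to flanking bulk. The product would be the 2-phenyl-4H-1,3,2-benzodioxaborin fused at C3'–C4' of ring B, F2. Transesterification with propane-1,3-diol in THF at rt would free the hydroxymethyl phenol. This returns at 15 and bypasses 14 and step 11.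

3. Step 6. The free 2'-hydroxyl may close onto the thallated enone (aurone formation), trivalent thallium may over-oxidize the very electron-rich ring B, or the nitric acid released may strip MOM groups early. The fallback sets out from 8 and closes ring C before the aryl shift. NaOAc in refluxing EtOH should effect oxa-Michael cyclization to the racemic flavanone 2-[4-(benzyloxy)-2-methoxy-6-(methoxymethoxy)phenyl]-7-(methoxymethoxy)chroman-4-one F3. A trivalent iodine reagent, [hydroxy(tosyloxy)iodo]benzene in CH(OMe)3–MeOH at rt to 50 °C, should then induce the known oxidative 2,3-aryl shift of flavanones to isoflavones. This returns at 10, which is carried through the acid treatment of step 7 to 11.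

**Further compounds**
F1 | step 12 | 4'-hydroxy-2'-methoxy-3'-(3-methylbut-3-en-1-yl)-7,6'-bis(triisopropylsilyloxy)isoflavone | COc1c(CCC(C)=C)c(O)cc(O[Si](C(C)C)(C(C)C)C(C)C)c1-c1coc2cc(O[Si](C(C)C)(C(C)C)C(C)C)ccc2c1=O
F2 | step 10 | 2-phenyl-4H-1,3,2-benzodioxaborin fused at C3'–C4' of ring B of 2'-methoxy-7,6'-bis(triisopropylsilyloxy)isoflavone | COc1c2c(cc(O[Si](C(C)C)(C(C)C)C(C)C)c1-c1coc3cc(O[Si](C(C)C)(C(C)C)C(C)C)ccc3c1=O)OB(c1ccccc1)OC2
F3 | step 6 | 2-[4-(benzyloxy)-2-methoxy-6-(methoxymethoxy)phenyl]-7-(methoxymethoxy)chroman-4-one (racemic) | COCOc1ccc2c(c1)OC(c1c(OC)cc(OCc3ccccc3)cc1OCOC)CC2=O
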